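The ash, alder and maple runs are what I have for Tuesday's and Monday's flasks, which share one charge and differ in time.

| flask | left-handed substrate | right-handed substrate | partner | remark | time |
|---|---|---|---|---|---|
| ash | 0.20 M | 0.20 M | 1 M | run made earlier |  |
| alder | 0.30 M | 0.30 M | 1 M | run made earlier |  |
| maple | 0.40 M | 0.40 M | 2 M | run made earlier |  |
| Tuesday's | 0.40 M | 0.40 M | 1.00 M |  | 3.0 min |
| Monday's | 0.40 M | 0.40 M | 1.00 M |  | 6.0 min |

| run | time / min | left-handed product / % | right-handed product / % |
|---|---|---|---|
| ash | 0.500 | 6.8 | 3.7 |
| ash | 1.00 | 8.0 | 7.2 |
| ash | 1.50 | 9.3 | 9.1 |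
| ash | 2.00 | 10.6 | 10.1 |
| ash | 2.50 | 11.5 | 10.4 |
| ash | 3.00 | 10.6 | 11.4 |
| alder | 0.200 | 5.0 | 1.1 |
| alder | 0.667 | 9.0 | 4.9 |
| alder | 1.00 | 7.8 | 7.5 |
| alder | 1.50 | 9.5 | 9.0 |
| alder | 2.50 | 10.4 | 10.0 |
| alder | 3.00 | 11.4 | 11.3 |
| maple | 0.667 | 12.2 | 10.0 |
| maple | 1.33 | 14.5 | 14.4 |
| maple | 2.00 | 16.4 | 15.7 |
| maple | 2.50 | 16.6 | 16.9 |
| maple | 3.00 | 17.6 | 16.6 |

(standard deviation of a reading: 0.5 percentage points)

- partner is single-handed; left-handed substrate and right-handed substrate are mirror images of each other, charged as a racemate, each of them at the stated concentration
- the numbers in the tables scatter by 0.5 percentage points (one standard deviation)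
- an excess is the difference of the two amounts in percent of their sum
- an excess is below zero if the other one leads
- the handed part of partner does not stay in what it makes, so the products of the two hands are mirror images too

* the flask that ends with the higher excess of left-handed product over right-handed product in the product, or "neither" when 2 percentage points or less lies between them (Tuesday's / Monday's / neither)
* excess of left-handed product over right-handed product in the product at the end, Tuesday's
* excess of left-handed product over right-handed product in the product at the end, Monday's

In the alder run the left-handed product leads by 3.9 percentage points at 0.200 min and by 0.1 points at 3.00 min, yet the two products together grow from 6.10% to 22.7%, so the lead shrinks while product is being made. The products are mirror images, so their equal mixture is where a turning of one into the other ends; I read this as kinetic control giving way to thermodynamic control, and I time the loss on the ash readings: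

excess at 0.500 min: 29.5%; excess at 1.00 min: 5.26%

time between them / ln(ratio of the excesses) = 0.290 min

This value, which carries the scatter of the two ash readings behind it, is the excess lifetime, the time in which the excess of the ash run falls by a factor e between those readings, and I count turnovers in it, taking it over unchanged from the ash run's 0.20 M of each substrate to the 0.40 M of Tuesday's and Monday's:

lifetimes needed from the ash reading at 0.500 min down to 2 points: 2.69

lifetimes available: Tuesday's 8.62, Monday's 19.0

Both flasks have more lifetimes than needed, so I expect both excesses below the margin and the answer neither.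

The forecast gives 0.5% for Tuesday's and 0% for Monday's, hence neither, holding that “the excess should be essentially zero”.

The simulation gives 1.01% for Tuesday's and 0.136% for Monday's, which is neither, with 0.87 points between them.

    partner + left-handed substrate → left-handed product (k = 0.0110 L mol⁻¹ s⁻¹)
    partner + right-handed substrate → right-handed product (k = 1.50 × 10⁻⁴ L mol⁻¹ s⁻¹)
    left-handed substrate ⇌ achiral form (K = 0.0180, k = 0.00640 s⁻¹)
    right-handed substrate ⇌ achiral form (K = 0.0180, k = 0.00640 s⁻¹)
    achiral form → waste (k = 0.0900 s⁻¹)
    left-handed product ⇌ right-handed product (k = 0.0540 s⁻¹)
    partner → decomposed reagent (k = 0.0150 s⁻¹)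
    partner ⇌ dormant form (K = 0.370, k = 0.00780 s⁻¹)

Tuesday's, read 8.62 lifetimes past the time of the ash reading, holds 1.01%, while the same flask read at 50 s, 1.15 lifetimes past that time and so fewer than the 2.69 needed, still holds 10.9%. In Tuesday's at 0.618 min, the half-life of partner by its turning into decomposed reagent is 0.77 min, shorter than the 2.5 min of left-handed substrate by its turning into left-handed product. At 3.00 min Tuesday's has 6.29% of its partner free, 0.0446 M in dormant form, and 60% of its left-handed substrate left.

(The earlier runs and the new flask were generated by integration with constants of no real substance, noise included.)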